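The fraction of substrate left at 15.0 h holds across a charge ratio of 15.4: 53% in Thursday's run, 52% in Friday's. So read its loss as first order, with k = 0.0436 /h.

all flasks: gas 1.2 mM (held)
- Thursday's: substrate 9.1 mM; run made earlier
- Friday's: substrate 140 mM; run made earlier
- ash: substrate 28 mM; time 15 h
- maple: substrate 120 mM; time 15 h
- cedar: substrate 8.0 mM; time 15 h
- birch: substrate 40 mM; time 15 h
- alder: substrate 80 mM; time 15 h

| run | time / h | target / % | substrate / % |
|---|---|---|---|
| Thursday's | 1.00 | 0 | 93 |
| Thursday's | 3.00 | 5 | 90 |
| Thursday's | 5.00 | 12 | 81 |
| Thursday's | 8.00 | 24 | 69 |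
| Thursday's | 12.0 | 34 | 59 |
| Thursday's | 15.0 | 44 | 53 |
| Friday's | 1.00 | 1 | 93 |
| Friday's | 3.00 | 0 | 89 |
| Friday's | 5.00 | 2 | 81 |
| Friday's | 8.00 | 5 | 72 |
| Friday's | 12.0 | 7 | 57 |
| Friday's | 15.0 | 10 | 52 |

(standard deviation of a reading: 1.5 percentage points)

- the analysis behind the earlier runs scatters by 1.5 percentage points, standard deviation
- at the start none of the gas is in solution

1. the flasks put in order of amount of target, in percent of the substrate charged, best first, at 15 h (ash / maple / cedar / birch / alder)
2. the amount of target, in percent of the substrate charged of the flask you put first, at 15 h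
3. the amount of target, in percent of the substrate charged of the flask you put last, at 15 h

Reckon the rate of target formation. The substrate's supply at the start is k·c(substrate), which is 5.23 mM/h in maple and 0.349 mM/h in cedar. Friday's target reads 14.0 mM at 15.0 h, less than the 67.2 mM of substrate lost by then. Call the uptake ceiling 0.933 mM/h: the mean rate of target formation read from Friday's run, carried over to a flask whose supply stays above it. The gas is held at 1.2 mM and starts out of solution, so suspect its uptake as the rate-limiting step.

Now apply the ceiling to maple. It cuts the starting supply by a factor 0.178. Reckon the substrate's decay to lower the supply to 2.72 mM/h by 15 h, still more than the ceiling. So reckon the rate flat in maple, which integrates to J·t, or 11.7% of maple's charge. Cedar's supply starts less than the ceiling, so expect about Thursday's 44% there. Put cedar, with the smallest charge, first and maple, with the largest, last, and the others by rising charge between them.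

The forecast gives cedar > ash > birch > alder > maple, with 44% and 11.5%, citing “gas transfer capping target formation at about 1 mM/h”.

The flasks give cedar > ash > birch > alder > maple, with cedar at 43.0% and maple at 13.0%, which is more than the ceiling's 11.7%.

    substrate → intermediate (k = 1.20 × 10⁻⁵ /s)
    partner + intermediate → target (k = 0.160 /M/s)
    2 intermediate → homo product (k = 0.00150 /M/s)
    gas ⇌ partner, rate k4*(csat - [partner]) (kL = 2.80 × 10⁻⁴ /s)

In maple the substrate fell to 52.3% by 15.0 h, while partner stood at 0.124 mM at 7.50 h and 0.136 mM at 15.0 h against a saturation of 1.2 mM, made 1.00 times as fast as it was used up at 15.0 h. In maple the intermediate stood at 12.6% at 7.50 h and 11.3% at 15.0 h, when homo product held 23.4% of the charge and target 13.0%.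

For maple read at 10 h, the ceiling gives 7.78%. The computed flask holds 8.50% of target.

All runs stem from a simulated flask for an exercise; the scatter is artificial.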